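## The problem

Target 13 is built from two 7-methoxycoumarin units, each carrying at C8 a 1,2-dioxygenated 3-methylbut-3-enyl chain, and the two benzylic carbons C1' and C1'' share one oxygen atom. This Ar–CH–O–CH–Ar ether is di-secondary and doubly benzylic, and each of its carbons sits between a methoxy group and the pyranone oxygen of its ring, so joining two alcohols there would be slow and would run through benzylic cations. There are four stereocentres: C1' (R) and C1'' (S) form a meso-type pair, while the carbinol carbons C2' and C2'' are both R, so one half has the like (1'R,2'R) and the other the unlike (1''S,2''R) arrangement. The benzylic pair can be fixed as a relative relationship inside a ring, but the two carbinols cannot both be derived from their benzylic neighbours by one substrate rule, because the halves are mirror-related at C1'/C1'' and the same rule would give opposite absolute configurations; a reagent must impose one absolute sense on both. The coumarin lactones exclude organolithium and Grignard reagents, dissolving metals and prolonged strong base. The allylic alcohols and the activated dibenzylic ether are acid-sensitive, and any precursor with a carbonyl group at C2' has an enolisable benzylic hydrogen at C1'. The enabling feature is that C1', the ether oxygen and C1'' with their aryl groups map onto C2, O1 and C5 of a 2,5-diarylfuran, with C2' and C2'' as C3 and C4. The ether oxygen can therefore come from furan, the 1'R,1''S pair is the cis (meso) 2,5-dihydro level of that ring, and the ring C3=C4 bond is where the ring is opened afterwards.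

## Retrosynthesis

The two bonds C2'–C3' and C2''–C3'' are cut first. This leads from 13 to the meso dialdehyde 10 and two equivalents of 2-bromopropene 11, one for each formyl group, joined through the isopropenylchromium species 12. The neighbouring cuts are worse: a C1'–C2' cut needs a benzylic anion beside an ether oxygen, and a C1'–O cut returns to the hindered etherification. The cut removes two stereocentres and leaves a precursor with a mirror plane. The forward reaction must add the same alkenyl group to the Re face of both formyl groups. Because the halves of 10 are mirror images, any intrinsic facial bias of the substrate is matched in one half and opposed in the other, so the reagent must dominate. It must also be non-basic and inert to lactones, which points to a ligand-bearing organochromium reagent. The symmetry of 10 helps: one wrong addition gives a meso diastereomer, and only two wrong additions give the enantiomer of 13.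

The two formyl carbons of 10 are reconnected to a C=C bond, giving the meso cis-2,5-dihydrofuran 8 by way of the cis-diol 9. Osmylation followed by glycol cleavage is preferred to ozonolysis for two reasons. OsO4 should distinguish the ring alkene from the coumarin C3–C4 bonds more reliably than ozone. Diol 9 is also a stable meso compound from which the labile 10 can be released under anhydrous, non-basic conditions just before use. The forward steps need only chemoselectivity, since the carbinol centres of 9 are destroyed again.

In 8 the two benzylic C–H bonds are removed, which leads to the flat, achiral furan 7. This is the disconnection that carries the plan. A C–O cut of 8 would mean cyclising a 1,4-diol through a benzylic cation, and a C=C cut (ring-closing metathesis) would first require the difficult meso ether. Removing two hydrogens instead keeps the C–O–C unit intact from furan and reduces the control of two centres to one facial choice. The forward step must place a proton on C2 and a hydride on C5 of 7 on the same face, stop at the dihydro level and leave both coumarin rings untouched.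

Furan 7 is cut at both aryl–furyl bonds into two equivalents of 8-iodo-7-methoxycoumarin 3 and one of 2,5-bis(tributylstannyl)furan 6. An sp2–sp2 cross-coupling is the most dependable C–C bond formation at this di-ortho-substituted carbon. The stannane is chosen over a double C–H arylation of the volatile parent furan, where mono-arylation and the hindered iodide make the outcome uncertain, and over furylboron reagents, which protodeboronate easily. The forward reaction must couple twice under conditions neutral to the lactone.

Iodide 3 is traced through phenol 2 to umbelliferone 1, by removing the methyl group and then the iodine, which enters ortho to the phenol at C8. Stannane 6 is traced through 2,5-dilithiofuran 5 to furan 4. All three starting materials (1, 4 and 11) are commercial.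

## Roads not taken

Alternative 1: The aryl–C1' and aryl–C1'' bonds are cut instead. The meso acetonide A1, a 2,5-cis-diaryl-3,4-O-isopropylidenetetrahydrofuran, would arise when two equivalents of the 8-coumarinylzinc reagent A2 displace both anomeric acetates of the furanoid bis-acetal A3 through oxocarbenium ions, each time anti to the acetonide. Its merit is real: the cis relationship is enforced twice by the convex face of a bicyclic acetal, a control element independent of hydride delivery and probably more secure than the facial choice in step 5. A1 is also simply the acetonide of diol 9, so this road joins the chosen one just before step 7, and no 2,5-dihydrofuran is ever exposed to acid. Its weak points lie in the bond formation. A di-ortho-substituted arylzinc is a poor nucleophile towards oxocarbenium ions, the second ionisation occurs beside an aryl group already in place, and the acetonide must survive two Lewis-acid activations. A3 costs several steps from a furan acetal, and a deprotection is added. The chosen plan sets against this a robust sp2–sp2 coupling at the same hindered carbon and a shorter sequence, and accepts in exchange a less certain cis selectivity confined to one step.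

Alternative 2: Here the carbinol C–O bonds are traced back to oxiranes. The bis-epoxide A4 would come from the meso bis(isobutenyl) ether A5 by two epoxidations with a fructose-derived dioxirane, and base- or aluminium-mediated isomerisation of A4 would give 13. In its stereodefining step this road is stronger than the chosen one. Trisubstituted alkenes are the best substrates for that catalyst, and the reagent imposes one absolute face on both halves without having to override an opposing substrate bias as directly as the organochromium addition must. A5 also has no enolisable centre. Its weakness is that A5 itself is left unsolved. The meso diaryl ether would have to come from etherification of hindered benzylic–allylic partners, which proceeds by ionisation with loss of the meso relationship and allylic transposition. The alkaline peroxymonosulfate buffer and the isomerisation reagents also meet two lactones, and two steps are added after the ether is made. The chosen plan supplies exactly what this road lacks, the meso ether, and can reach A5 from dialdehyde 10 by olefination. The endgame of this alternative is therefore kept as the reserve for step 8, while the direct alkenylation saves two steps.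

Alternative 3: One carbinol C–H bond is cut. The mono-silyl ether A6 would arise from the enone A7, whose C1' epimers interconvert, by transfer hydrogenation with RuCl(p-cymene)(TsDPEN) and HCO2H/Et3N under dynamic kinetic resolution; desilylation would follow. Its merit is that it turns the lability of the benzylic centre, a liability in step 7 of the chosen plan, into the control element, and sets C1' and C2' together without forcing a mismatched addition. The weaknesses are structural. A7 already contains the complete, differently protected other half, so two further stereocentres need their own enantioselective synthesis, and the hindered ether must still be made before the key step. The enone invites conjugate reduction by the ruthenium hydride and addition of formate or amine. The resolution also needs fast enolisation at C1', which the di-ortho-substituted aryl group disfavours because it cannot become coplanar with the enol. The two C1' epimers are diastereomers because of the remote centres, so their relative rates are not governed by the catalyst alone. The chosen plan is shorter, treats both halves at once through the hidden symmetry, and relies on statistical amplification of enantiopurity in place of a resolution.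

Key step: step 5

Assumption: the oxazoline–sulfonamide ligand of step 8 is used as the enantiomer that delivers alkenyl groups to the Re face of aldehydes, and this sense is taken to carry over from simple aldehydes to 10.

Step 1
Reactants: 1 umbelliferone (7-hydroxy-2H-chromen-2-one)
Product: 2 7-hydroxy-8-iodo-2H-chromen-2-one
Conditions: I2, KI, 20% aq. NH3, 0 °C to rt; then aq. H2SO4
Reagents that add atoms: iodine, II
Why: Electrophilic aromatic iodination of the phenoxide; in 7-hydroxycoumarins C8, ortho to the phenoxide and next to the ring oxygen, is the most nucleophilic position, so mono-iodination there is the established outcome.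

Step 2
Reactants: 2 7-hydroxy-8-iodo-2H-chromen-2-one
Product: 3 8-iodo-7-methoxy-2H-chromen-2-one
Conditions: MeI, K2CO3, acetone, reflux
Reagents that add atoms: iodomethane, CI
Why: Williamson ether synthesis on the acidic phenol; the lactone is stable to carbonate in acetone.

Step 3
Reactants: 4 furan
Product: 6 2,5-bis(tributylstannyl)furan, via 2,5-dilithiofuran 5 (not isolated)
Conditions: n-BuLi (2.5 equiv), TMEDA, hexane, reflux; then Bu3SnCl (2.5 equiv), THF, −78 °C to rt
Reagents that add atoms: tributyltin chloride (2 equiv incorporated), CCCC[Sn](Cl)(CCCC)CCCC
Why: Twofold α-lithiation of furan under diamine activation followed by electrophilic stannylation of both C–Li bonds; the oxygen directs both metalations to C2 and C5, and each C–Li bond takes up one equivalent of Bu3SnCl.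

Step 4
Reactants: 3 8-iodo-7-methoxy-2H-chromen-2-one (2 equiv incorporated, 2.2 equiv charged); 6 2,5-bis(tributylstannyl)furan
Product: 7 2,5-bis(7-methoxy-2-oxo-2H-chromen-8-yl)furan
Conditions: Pd(PPh3)4 (cat.), CuI (cat.), CsF, DMF, 60 °C
Reagents that add atoms: 8-iodo-7-methoxy-2H-chromen-2-one (the second equivalent of 3), COc1ccc2ccc(=O)oc2c1I
Why: Twofold Stille cross-coupling: zerovalent palladium inserts into the C–I bond of 3, copper- and fluoride-assisted transmetalation from tin and reductive elimination follow, and the cycle repeats with a second molecule of 3 at the second stannyl group. The conditions are neutral to the lactone and the small furyl partner tolerates the two ortho substituents.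

Step 5
Reactants: 7 2,5-bis(7-methoxy-2-oxo-2H-chromen-8-yl)furan
Product: 8 (2R,5S)-2,5-bis(7-methoxy-2-oxo-2H-chromen-8-yl)-2,5-dihydrofuran (meso, aryl groups cis)
Conditions: Et3SiH (1.2 equiv), CF3CO2H (2 equiv), (CF3)2CHOH–CH2Cl2, 0 °C; NaHCO3 quench
Reagents that add atoms: none
Why: This is an ionic hydrogenation, the known protic acid/hydrosilane reduction of furans to 2,5-dihydrofurans. The acid protonates the furan at C2, which gives the most delocalised cation: an allyl cation whose C5 end is an oxocarbenium carbon further stabilised by its ortho-methoxy aryl group. Et3SiH then transfers hydride to C5 and trifluoroacetate takes up the silyl cation. No ring is closed; the five-membered ring and its C–O–C unit come intact from furan, and the only new bonds are C2–H and C5–H. The two new stereocentres (later C1' and C1'') are set relative to each other in the hydride transfer: the bulky aryl group on the already tetrahedral C2 shields one face of the flat cation, so the silane should approach C5 from the side of the C2 hydrogen and the aryl groups end up cis. The step needs cis over trans selectivity, which rests on that shielding, and 2,5- over 2,3-reduction, which rests on the larger positive charge at the oxygen- and aryl-bearing C5. It must also stop at the dihydro stage; the isolated alkene of 8 is far less basic than the furan, and limited silane, low temperature and immediate quench guard against ring opening. The coumarin C3–C4 bonds are electron-poor enoates that are not protonated at carbon under these conditions.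

Step 6
Reactants: 8 (2R,5S)-2,5-bis(7-methoxy-2-oxo-2H-chromen-8-yl)-2,5-dihydrofuran
Product: 9 (2R,3S,4R,5S)-2,5-bis(7-methoxy-2-oxo-2H-chromen-8-yl)tetrahydrofuran-3,4-diol (meso; hydroxyl groups cis to each other and trans to the aryl groups)
Conditions: OsO4 (cat.), N-methylmorpholine N-oxide, acetone–H2O, rt
Reagents that add atoms: osmium tetroxide, O=[Os](=O)(=O)=O; N-methylmorpholine N-oxide, C[N+]1([O-])CCOCC1; water, O
Why: Upjohn dihydroxylation: OsO4 adds to the only electron-rich non-aromatic alkene from the face away from the two aryl groups, while the electron-poor coumarin C3–C4 bonds react much more slowly. The two carbinol centres are erased in step 7, so their configuration does not matter.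

Step 7
Reactants: 9 (2R,3S,4R,5S)-2,5-bis(7-methoxy-2-oxo-2H-chromen-8-yl)tetrahydrofuran-3,4-diol
Product: 10 (2R,2'S)-2,2'-oxybis[2-(7-methoxy-2-oxo-2H-chromen-8-yl)acetaldehyde] (meso)
Conditions: Pb(OAc)4, CH2Cl2, 0 °C; filtration through Celite, toluene chase, used at once
Reagents that add atoms: none
Why: Criegee glycol cleavage: the cis-diol forms a cyclic lead diester that fragments to the two formyl groups under anhydrous, non-basic conditions, which should preserve the enolisable benzylic centres. The twisted di-ortho-substituted aryl groups cannot conjugate with an enol and so further slow epimerisation.

Step 8
Reactants: 10 (2R,2'S)-2,2'-oxybis[2-(7-methoxy-2-oxo-2H-chromen-8-yl)acetaldehyde]; 11 2-bromopropene (2 equiv incorporated, one per formyl group; 4 equiv charged)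
Product: 13 8-[(1R,2R)-2-hydroxy-1-{[(1S,2R)-2-hydroxy-1-(7-methoxy-2-oxo-2H-chromen-8-yl)-3-methylbut-3-en-1-yl]oxy}-3-methylbut-3-en-1-yl]-7-methoxy-2H-chromen-2-one (target), via isopropenylchromium dichloride 12 (not isolated)
Conditions: CrCl2 (8 equiv), chiral N-[2-(4-isopropyl-4,5-dihydrooxazol-2-yl)-6-methylphenyl]methanesulfonamide (Re-selective enantiomer, stoichiometric to chromium), Et3N, THF, rt; then NiCl2 (cat.), 11 (4 equiv), 10, 0 °C to rt; aq. ethylenediamine work-up
Reagents that add atoms: 2-bromopropene (the second equivalent of 11), C=C(C)Br
Why: Twofold ligand-controlled Nozaki–Hiyama–Kishi reaction: zerovalent nickel inserts into the C–Br bond of 11, transmetalation to chromium gives 12 bound to the chiral sulfonamide, and one equivalent of 12 adds to the Re face of each of the two formyl groups, so two isopropenyl units from two equivalents of 11 are built in and C2' and C2'' both become R. The reagent is non-basic and does not attack lactones, and organochromium additions show only a modest intrinsic bias with α-alkoxy aldehydes, so the ligand should dominate in the mismatched half as well. Because 10 is meso, one wrong addition gives a separable meso diastereomer and only two give the enantiomer, so the enantiopurity of 13 should exceed the selectivity of a single addition.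

Compound list

1 | umbelliferone (7-hydroxy-2H-chromen-2-one) | O=c1ccc2ccc(O)cc2o1 | starting material
2 | 7-hydroxy-8-iodo-2H-chromen-2-one | O=c1ccc2ccc(O)c(I)c2o1 | intermediate
3 | 8-iodo-7-methoxy-2H-chromen-2-one | COc1ccc2ccc(=O)oc2c1I | intermediate
4 | furan | c1ccoc1 | starting material
5 | 2,5-dilithiofuran | [Li]c1ccc([Li])o1 | intermediate
6 | 2,5-bis(tributylstannyl)furan | CCCC[Sn](CCCC)(CCCC)c1ccc(o1)[Sn](CCCC)(CCCC)CCCC | intermediate
7 | 2,5-bis(7-methoxy-2-oxo-2H-chromen-8-yl)furan | COc1ccc2ccc(=O)oc2c1-c3ccc(o3)-c4c(OC)ccc5ccc(=O)oc45 | intermediate
8 | (2R,5S)-2,5-bis(7-methoxy-2-oxo-2H-chromen-8-yl)-2,5-dihydrofuran (meso, cis) | COc1ccc2ccc(=O)oc2c1[C@H]3C=C[C@H](O3)c4c(OC)ccc5ccc(=O)oc45 | intermediate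
9 | (2R,3S,4R,5S)-2,5-bis(7-methoxy-2-oxo-2H-chromen-8-yl)tetrahydrofuran-3,4-diol (meso) | COc1ccc2ccc(=O)oc2c1[C@H]3O[C@@H](c4c(OC)ccc5ccc(=O)oc45)[C@H](O)[C@@H]3O | intermediate
10 | (2R,2'S)-2,2'-oxybis[2-(7-methoxy-2-oxo-2H-chromen-8-yl)acetaldehyde] (meso) | O=C[C@H](O[C@@H](c1c(OC)ccc2ccc(=O)oc12)C=O)c1c(OC)ccc2ccc(=O)oc12 | intermediate
11 | 2-bromopropene | C=C(C)Br | starting material
12 | isopropenylchromium dichloride (prop-1-en-2-yl on trivalent chromium; ligand-bound in the flask) | C=C(C)[Cr](Cl)Cl | intermediate
13 | 8-[(1R,2R)-2-hydroxy-1-{[(1S,2R)-2-hydroxy-1-(7-methoxy-2-oxo-2H-chromen-8-yl)-3-methylbut-3-en-1-yl]oxy}-3-methylbut-3-en-1-yl]-7-methoxy-2H-chromen-2-one | C=C(C)[C@@H](O)[C@H](O[C@@H](c1c(OC)ccc2ccc(=O)oc12)[C@H](O)C(=C)C)c1c(OC)ccc2ccc(=O)oc12 | target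

Total step count: 8. Longest linear sequence: 7 steps (steps 1, 2, 4, 5, 6, 7, 8); step 3 is a one-step side branch.

Steps least certain to work

Step 5 (key step). The most likely failure is insufficient facial discrimination in the hydride transfer, because the two faces of the cation differ only through a substituent three atoms away; the trans (racemic) dihydrofuran would then accompany the meso compound. Hydride delivery to C3 instead of the hindered C5 is also possible; it would give an enol ether that is protonated and reduced again to the tetrahydrofuran. The doubly activated benzylic–allylic C–O bond of the product may ionise in acid, and the twisted, electron-poor diarylfuran may resist protonation. Fallback, setting out from 7 and returning at 8: oxidative 2,5-dimethoxylation with Br2 in MeOH buffered by KOAc at −40 °C would give the bis-ketal 2,5-dimethoxy-2,5-bis(7-methoxy-2-oxo-2H-chromen-8-yl)-2,5-dihydrofuran F1. Et3SiH with TMSOTf in CH2Cl2 at −78 °C would then replace both methoxy groups by hydrogen through the oxocarbenium ions. This generates the cations from a ketal under aprotic conditions at low temperature, where steric discrimination should be sharper, a bulkier silane can be chosen, and the product never meets a strong protic acid. It passes through the same cation as step 5, so it would not correct an intrinsic facial preference of that cation.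

Step 8. The likely failures are poor facial selectivity at the formyl group of the 1'R half, where the ligand must override the substrate's own preference, and a slow second addition if the chromium alkoxide formed in the first addition closes onto the remaining formyl group as a six-membered lactolate, so that only one of the two required isopropenyl groups is transferred. The aldehyde carbons are also shielded by the neighbouring aryl groups, which may lower reactivity. Fallback, setting out from 10 and returning at 13: twofold Wittig olefination with isopropylidenetriphenylphosphorane (isopropyltriphenylphosphonium iodide, KN(SiMe3)2, THF, −78 °C) would give the meso bis(isobutenyl) ether F2, identical with A5, whose benzylic centres are no longer enolisable. Shi epoxidation of both alkenes (fructose-derived ketone of the enantiomeric series that makes both oxirane CH carbons S, KHSO5, K2CO3 buffer, MeCN–dimethoxymethane–H2O, 0 °C) would give the bis-epoxide F3, identical with A4. Al(OiPr)3 in refluxing toluene would isomerise both oxiranes to the isopropenyl carbinols, leaving the C2'–O and C2''–O bonds untouched.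

Step 7. The likely failure is epimerisation at the benzylic carbons through enolisation of the free dialdehyde, together with uncontrolled hydration and oligomerisation on handling. Fallback, setting out from 9 and returning at 10: cleavage with NaIO4 in THF–H2O at 0 °C and deliberate isolation of the product as its cyclic hydrate, (3R,5S)-3,5-bis(7-methoxy-2-oxo-2H-chromen-8-yl)-1,4-dioxane-2,6-diol F4. This form has no carbonyl group, and its cis-3,5-diaryl (diequatorial) arrangement corresponds to the meso series and should be the thermodynamically preferred one. Dehydration over 4 Å molecular sieves in THF directly before step 8 would release 10.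

Step 4. The likely failure is an incomplete second coupling at the di-ortho-substituted iodide, with protodestannylation of the mono-coupled furylstannane and homocoupling as competing processes. Fallback, setting out from 3 and returning at 7: Suzuki–Miyaura coupling of 3 with potassium furan-2-yltrifluoroborate (Pd(OAc)2, RuPhos, Na2CO3, EtOH, 85 °C) would give 8-(furan-2-yl)-7-methoxy-2H-chromen-2-one F5. Direct C5–H arylation of F5 with a second equivalent of 3 (Pd(OAc)2, KOAc, DMA, 130 °C) would then give 7, so the two aryl groups are installed one at a time by different mechanisms.

Further compounds

F1 | step 5 | 2,5-dimethoxy-2,5-bis(7-methoxy-2-oxo-2H-chromen-8-yl)-2,5-dihydrofuran (cis/trans mixture) | COc1ccc2ccc(=O)oc2c1C3(OC)C=CC(OC)(O3)c4c(OC)ccc5ccc(=O)oc45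
F2 | step 8 | meso 8,8'-[oxybis(3-methylbut-2-ene-1,1-diyl)]bis(7-methoxy-2H-chromen-2-one) | CC(C)=C[C@H](O[C@@H](c1c(OC)ccc2ccc(=O)oc12)C=C(C)C)c1c(OC)ccc2ccc(=O)oc12
F3 | step 8 | bis-epoxide of F2 with both oxirane CH carbons S | CC1(C)O[C@H]1[C@H](O[C@@H](c2c(OC)ccc3ccc(=O)oc23)[C@@H]4OC4(C)C)c5c(OC)ccc6ccc(=O)oc56
F4 | step 7 | (3R,5S)-3,5-bis(7-methoxy-2-oxo-2H-chromen-8-yl)-1,4-dioxane-2,6-diol (cyclic hydrate of 10; hemiacetal centres undefined) | O1C(O)[C@H](O[C@@H](c2c(OC)ccc3ccc(=O)oc23)C1O)c4c(OC)ccc5ccc(=O)oc45
F5 | step 4 | 8-(furan-2-yl)-7-methoxy-2H-chromen-2-one | COc1ccc2ccc(=O)oc2c1-c1ccco1
A1 | alternative 1 | meso 2,5-cis-bis(7-methoxy-2-oxo-2H-chromen-8-yl)-3,4-O-isopropylidenetetrahydrofuran (aryl groups anti to the acetonide) | COc1ccc2ccc(=O)oc2c1[C@H]3O[C@@H](c4c(OC)ccc5ccc(=O)oc45)[C@@H]6OC(C)(C)O[C@H]36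
A2 | alternative 1 | (7-methoxy-2-oxo-2H-chromen-8-yl)zinc iodide | COc1ccc2ccc(=O)oc2c1[Zn]I
A3 | alternative 1 | 3,4-O-isopropylidenetetrahydrofuran-2,5-diyl diacetate (cis-fused, anomeric mixture) | CC(=O)OC1OC(OC(C)=O)[C@@H]2OC(C)(C)O[C@H]12
A4 | alternative 2 | bis-epoxide with both C2 oxygens in the target sense | CC1(C)O[C@H]1[C@H](O[C@@H](c1c(OC)ccc2ccc(=O)oc12)[C@@H]3OC3(C)C)c1c(OC)ccc2ccc(=O)oc12
A5 | alternative 2 | meso 8,8'-[oxybis(3-methylbut-2-ene-1,1-diyl)]bis(7-methoxy-2H-chromen-2-one) | CC(C)=C[C@H](O[C@@H](c1c(OC)ccc2ccc(=O)oc12)C=C(C)C)c1c(OC)ccc2ccc(=O)oc12
A6 | alternative 3 | target as its C2'' tert-butyldimethylsilyl ether | C=C(C)[C@@H](O)[C@H](O[C@@H](c1c(OC)ccc2ccc(=O)oc12)[C@H](O[Si](C)(C)C(C)(C)C)C(=C)C)c1c(OC)ccc2ccc(=O)oc12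
A7 | alternative 3 | C2'-ketone of A6 (isopropenyl ketone; C1' epimers interconverting) | C=C(C)C(=O)C(O[C@@H](c1c(OC)ccc2ccc(=O)oc12)[C@H](O[Si](C)(C)C(C)(C)C)C(=C)C)c1c(OC)ccc2ccc(=O)oc12
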